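## The problem

Target 13 is a twofold-symmetric bis(hydroxyquinone). Two identical, fully substituted 1,4-benzoquinone rings (C1/C4 carbonyls, 2-hydroxy, 5-methoxy, 6-methyl) are joined through their C3 atoms by an unbranched, saturated tridecane-1,13-diyl chain (C1'–C13'). No ring is fused and there is no stereocentre, so the difficulty is regiochemical and not stereochemical. Each ring carries four oxygens in three roles: two quinone carbonyls, one free hydroxyl next to the chain-bearing carbon, and one methyl ether next to the methyl-bearing carbon. A synthesis has to tell these oxygens apart. The tether has an odd number of carbons and is bound to both rings by C(sp2)–C(sp3) bonds, so it cannot come from joining two equal halves at the centre; an odd central piece must be attached at both ends. The hydroxyquinone is an acidic, chelating, redox-active vinylogous acid, and the neighbouring ring methoxy group is a vinylogous ester open to addition–elimination. Carbon–carbon bond formation with organometallic reagents therefore belongs at the arene oxidation level, with the quinones unveiled last. Two features make a short plan possible. The ring methyl and the chain are para to each other with oxygen on all four remaining carbons, so the aromatic progenitor has a latent mirror plane and can be drawn from 1 with a single desymmetrising event. The free hydroxyl on C2 sits next to C3, which carries C1', so C1' is the exocyclic carbon of an ortho-quinone methide (9); the tether then divides as 1 + 11 + 1 carbons, and the phenol oxygen returned by a conjugate addition is the one that ends as the free OH.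

## Retrosynthesis

**13 back to 10 (C–O changes only).** No skeletal bond is cut. The quinone carbonyls of 13 are traced to a para pair of methyl ethers and the free hydroxyl to an acetate, giving 12, then 11, then bis-phenol 10. Oxidising 10 directly is the neighbouring option, but it would use the phenol oxygen and its para methoxy group for the quinone. That gives a dimethoxyquinone whose two ether groups are vinylogous esters of equal standing, and the oxygen differentiation would be lost. Acylation switches the chain-side oxygen off and leaves one para pair of ether oxygens per ring. Compound 10 is a robust bis-arene with no sensitive group. The forward steps need an oxidant confined to that ether pair on both rings and a final deacylation that leaves the ring methoxy group alone.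

**10 back to two molecules of 6 and one of 8, through 9.** The C1'–C2' and C12'–C13' bonds are cut. Each half of 10 is an ortho-alkylphenol, the retron for 1,4-addition of a carbon nucleophile to ortho-quinone methide 9. Cutting the aryl–C1' bonds instead would call for metalated 2 and a thirteen-carbon dielectrophile. That is short, but it leaves all four oxygens as methyl ethers and again ends at the undifferentiated dimethoxyquinone. Cuts further inside the chain create unactivated C(sp3)–C(sp3) couplings and break the symmetry. The quinone methide cut uses the ring's own hydroxyl as activating group and returns it unprotected and marked. The 29-carbon skeleton falls into one C11 reagent (8) and two copies of one aromatic unit (6). The forward step must release 9 slowly in the presence of the nucleophile, direct attack to the exocyclic carbon, and consume both ends of 8.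

**8 back to 7.** The two carbon–magnesium bonds are traced to the carbon–bromine bonds of purchasable 7. The forward step has to suppress Wurtz coupling.

**6 back to 5 and 4.** The benzylic alcohol of 6 comes from aldehyde 5 and the carbonate from the phenol of salicylaldehyde 4. Installing the carbonate before reduction avoids having to distinguish two hydroxyl groups. The reduction must not pass through a basic metal alkoxide, which would start the quinone methide cascade prematurely.

**4 back to 3.** One O–CH3 bond is restored. In 3 the two methoxy groups ortho to the formyl group are equivalent by symmetry, so chelation-directed removal of one methyl group can give only 4. This is the single desymmetrising event of the route, and it places the free oxygen next to the future chain carbon.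

**3 back to 2 and 1.** The aryl–CHO bond and then the aryl–CH3 bond are cut. Both carbons enter by directed lithiation at a ring hydrogen flanked by two methoxy groups, and symmetry leaves no regiochemical choice. The neighbouring option builds the same pattern from a less oxygenated toluene by successive halogenation, methoxylation, hydroxylation and ortho-formylation; it needs more steps and relies on electrophilic substitution selectivity. Compound 1 already holds all four oxygens.

## Roads not taken

**Alternative 1:** Both carbocycles are disconnected. Bis-enone A1 reacts with two equivalents of a malonate diester under alkoxide base: Michael addition at each chain-bearing β-carbon, then Claisen closure of the ethyl-ketone enolate onto an ester, gives bis(cyclohexane-1,3-dione) A2. This forms four C–C bonds and two rings in one operation from cheap acyclic materials. The stereoisomer mixture does not matter, since decarboxylation and dehydrogenation lead to bis-resorcinol A3. The weak point is oxidation level. A3 has two of the four ring oxygens, both next to the methyl group. The two oxygens flanking the chain must be added by ring oxidations, and one resorcinol oxygen must be methylated selectively, all in duplicate. A1 also needs its own synthesis. This road is better on material cost and uses no organometallic step. The chosen plan sets against it an arene with all four oxygens in place from 1, so no C–O bond is formed after the chain is attached, and a shorter sequence.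

**Alternative 2:** The C2'=C3' and C11'=C12' bonds of diene A6 are disconnected. Two molecules of allyl-hydroxyquinone A4 undergo ruthenium-carbene-catalysed cross-metathesis with both ends of diene A5, and the two alkenes of A6 are then hydrogenated. The plan is convergent and the oxygen pattern is complete in A4, so no late oxidative demethylation is needed. On step count it is at least as good as the chosen plan. Its weak points are structural. A4 and A5 are both unhindered terminal olefins, so the metathesis is statistical: homodimers of A4, singly coupled product and oligomers of A5 are expected beside A6. The acidic, chelating hydroxyquinone can poison the catalyst. Metal-hydride isomerisation of the allyl group into conjugation would shorten the tether by one or two carbons and give homologues that are hard to separate from 13. Hydrogenation also reduces the quinones, which must then be re-oxidised. The chosen plan sets against the step-count advantage a tether of fixed length, introduced saturated and in one piece.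

**Alternative 3:** Both six-membered rings are disconnected between the chain-side carbonyl carbon and the methoxy-bearing carbon. Heating tethered bis(4-alkenyl-4-hydroxycyclobutenone) A7 opens each four-membered ring to a dienylketene, which closes by six-electron electrocyclisation and tautomerises to bis-hydroquinone A8. Mild oxidation and acid cleavage of the tert-butyl ethers would finish the synthesis. The merit is that A8 arrives at the hydroquinone level with all oxygens differentiated; in this respect the road is better than the chosen one, which needs a tetravalent cerium oxidation and a basic deacylation. The weak points lie before the key step. A7 requires a two-fold addition of a thirteen-carbon dimetal reagent to a squaric ester and an acid-mediated rearrangement that endangers the tert-butyl ethers. It then needs a two-fold, carbonyl-selective addition of a 2-methoxy-1-methylvinyl-lithium, a reagent that is not purchasable and is prone to β-elimination of methoxide. The chosen plan sets against this one two-directional organometallic step and ring carbons taken entirely from purchasable 1.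

Key step: step 7

Remark on the chemistry: 13 is achiral, so the SMILES strings carry no stereodescriptors; 1 and 7 are taken as purchasable.

## Route

Step 1
Reactants: 1 1,2,4,5-tetramethoxybenzene
Product: 2 1,2,4,5-tetramethoxy-3-methylbenzene
Conditions: n-BuLi (1.05 equiv), THF, 0 °C to rt; CH3I, 0 °C to rt
Reagents that add atoms: iodomethane, CI
Why: Directed ortho-metalation; each ring hydrogen of 1 lies between two methoxy groups and the two are equivalent, so one is removed cleanly and the aryllithium is methylated by SN2 attack on CH3I, with the base held near one equivalent to suppress dimethylation.

Step 2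
Reactants: 2 1,2,4,5-tetramethoxy-3-methylbenzene
Product: 3 2,3,5,6-tetramethoxy-4-methylbenzaldehyde
Conditions: n-BuLi, TMEDA, THF, 0 °C; DMF, −78 °C to rt; 1 M HCl
Reagents that add atoms: N,N-dimethylformamide, CN(C)C=O
Why: Second directed ortho-metalation at the only remaining ring hydrogen, again flanked by two methoxy groups, followed by formylation of the aryllithium with DMF; the tetrahedral adduct survives until acidic work-up, so over-addition is not expected.

Step 3
Reactants: 3 2,3,5,6-tetramethoxy-4-methylbenzaldehyde
Product: 4 2-hydroxy-3,5,6-trimethoxy-4-methylbenzaldehyde
Conditions: BCl3 (1.1 equiv), CH2Cl2, −78 to 0 °C; H2O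
Reagents that add atoms: none
Why: Chelation-controlled Lewis-acid ether cleavage; BCl3 bridges the formyl oxygen and an ortho methoxy oxygen and chloride removes that methyl group, the two ortho ethers are equivalent so one product should form, and the resulting six-membered boron chelate protects the second ortho ether and the two meta ethers at this stoichiometry and temperature.

Step 4
Reactants: 4 2-hydroxy-3,5,6-trimethoxy-4-methylbenzaldehyde
Product: 5 tert-butyl (2-formyl-3,4,6-trimethoxy-5-methylphenyl) carbonate
Conditions: Boc2O, i-Pr2NEt, DMAP (cat.), THF, rt
Reagents that add atoms: di-tert-butyl dicarbonate, CC(C)(C)OC(=O)OC(=O)OC(C)(C)C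
Why: DMAP-catalysed O-tert-butoxycarbonylation of a phenol, the standard entry to O-Boc salicylaldehydes; the aldehyde is inert and there is no second hydroxyl to compete.

Step 5
Reactants: 5 tert-butyl (2-formyl-3,4,6-trimethoxy-5-methylphenyl) carbonate
Product: 6 tert-butyl [2-(hydroxymethyl)-3,4,6-trimethoxy-5-methylphenyl] carbonate
Conditions: BH3·THF, THF, 0 °C; pH 7 phosphate buffer
Reagents that add atoms: none
Why: Electrophilic borane reduction of the aldehyde gives a neutral trialkoxyborane and not a basic metal alkoxide, so the carbonate should not shift to the benzylic oxygen and the quinone methide cascade should stay dormant; neutral hydrolysis then frees the alcohol.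

Step 6
Reactants: 7 1,11-dibromoundecane
Product: 8 undecane-1,11-diylbis(magnesium bromide), used as a titrated THF solution
Conditions: Mg turnings (excess, I2-activated), THF, slow addition of 7, 40 °C
Reagents that add atoms: magnesium, [Mg]
Why: Grignard formation by insertion of magnesium into both primary C–Br bonds; slow addition to excess metal keeps the bromide concentration low and disfavours Wurtz coupling, and the eleven-carbon spacer is too long for cyclisation.

Step 7
Reactants: 6 tert-butyl [2-(hydroxymethyl)-3,4,6-trimethoxy-5-methylphenyl] carbonate (two molecules, 2.3 equiv), 8 undecane-1,11-diylbis(magnesium bromide)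
Product: 10 2,2'-(tridecane-1,13-diyl)bis(3,4,6-trimethoxy-5-methylphenol), via ortho-quinone methide 9 (not isolated)
Conditions: 6, CH3MgCl (1.0 equiv per 6), THF, −78 °C; then 8 (1.0 equiv, THF), −78 °C to rt; aq NH4Cl
Reagents that add atoms: none
Why: CH3MgCl deprotonates the benzylic alcohol with loss of methane, giving a magnesium alkoxide that is stable at −78 °C. On warming, the alkoxide attacks the neighbouring carbonate carbonyl through a six-membered transition state, the tert-butoxycarbonyl group moves to the benzylic oxygen, and the freed phenoxide expels tert-butyl carbonate to give ortho-quinone methide 9 (2,4,5-trimethoxy-3-methyl-6-methylidenecyclohexa-2,4-dien-1-one). Each carbon–magnesium bond of 8 then adds in 1,4-fashion to the exocyclic CH2 of one molecule of 9, forming the C1'–C2' and C12'–C13' bonds and returning each ring as a magnesium phenoxide. The closest known reaction type is Grignard addition to ortho-quinone methides released at low temperature from O-Boc salicyl alcohols, run here at both ends of one chain. No ring is closed and no stereocentre is formed. The step needs attack at the exocyclic carbon and must outrun quinone methide dimerisation: rearomatisation favours 1,4-addition, every ring carbon of 9 is substituted so ring attack is blocked, and slow release of the donor-stabilised 9 in the presence of the nucleophile keeps its concentration low. A small excess of 6 is used so that both ends of 8 are consumed. The phenol that emerges is the oxygen next to the chain, the one that becomes the free hydroxyl of 13.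

Step 8
Reactants: 10 2,2'-(tridecane-1,13-diyl)bis(3,4,6-trimethoxy-5-methylphenol)
Product: 11 2,2'-(tridecane-1,13-diyl)bis(3,4,6-trimethoxy-5-methylphenyl) diacetate
Conditions: Ac2O, pyridine, DMAP (cat.), CH2Cl2, rt
Reagents that add atoms: acetic anhydride, CC(=O)OC(C)=O
Why: DMAP-catalysed acylation of the two hindered phenols; the ester makes the chain-side oxygen electron-poor so that it should not take part in the oxidation that follows.

Step 9
Reactants: 11 2,2'-(tridecane-1,13-diyl)bis(3,4,6-trimethoxy-5-methylphenyl) diacetate
Product: 12 3,3'-(tridecane-1,13-diyl)bis(2-acetoxy-5-methoxy-6-methylcyclohexa-2,5-diene-1,4-dione)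
Conditions: (NH4)2Ce(NO3)6 (6 equiv), MeCN/H2O/CH2Cl2, 0 °C
Reagents that add atoms: water, O
Why: Oxidative demethylation of a para-dimethoxyarene by the tetravalent cerium salt (two one-electron oxidations, water attack at the ether-bearing carbons, loss of methanol); positions 3 and 6 of each aryl acetate hold the only para pair of ether oxygens, so the acetoxy group and the methoxy group para to it should be retained.

Step 10
Reactants: 12 3,3'-(tridecane-1,13-diyl)bis(2-acetoxy-5-methoxy-6-methylcyclohexa-2,5-diene-1,4-dione)
Product: 13 3,3'-(tridecane-1,13-diyl)bis(2-hydroxy-5-methoxy-6-methylcyclohexa-2,5-diene-1,4-dione)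
Conditions: K2CO3 (2.2 equiv), dry degassed MeOH, 0 °C; dilute HCl
Reagents that add atoms: none
Why: Transesterification of an acetoxyquinone, a vinylogous anhydride, should be fast at 0 °C; with methoxide as the only nucleophile any addition–elimination at the ring methoxy carbon is degenerate, and acidification returns the neutral hydroxyquinone.

## Compound list

1 | 1,2,4,5-tetramethoxybenzene | COc1cc(OC)c(OC)cc1OC | starting material
2 | 1,2,4,5-tetramethoxy-3-methylbenzene | Cc1c(OC)c(OC)cc(OC)c1OC | intermediate
3 | 2,3,5,6-tetramethoxy-4-methylbenzaldehyde | Cc1c(OC)c(OC)c(C=O)c(OC)c1OC | intermediate
4 | 2-hydroxy-3,5,6-trimethoxy-4-methylbenzaldehyde | Cc1c(OC)c(O)c(C=O)c(OC)c1OC | intermediate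
5 | tert-butyl (2-formyl-3,4,6-trimethoxy-5-methylphenyl) carbonate | CC(C)(C)OC(=O)Oc1c(OC)c(C)c(OC)c(OC)c1C=O | intermediate
6 | tert-butyl [2-(hydroxymethyl)-3,4,6-trimethoxy-5-methylphenyl] carbonate | CC(C)(C)OC(=O)Oc1c(OC)c(C)c(OC)c(OC)c1CO | intermediate
7 | 1,11-dibromoundecane | BrCCCCCCCCCCCBr | starting material
8 | undecane-1,11-diylbis(magnesium bromide) | Br[Mg]CCCCCCCCCCC[Mg]Br | intermediate
9 | 2,4,5-trimethoxy-3-methyl-6-methylidenecyclohexa-2,4-dien-1-one (ortho-quinone methide, not isolated) | C=C1C(=O)C(OC)=C(C)C(OC)=C1OC | intermediate
10 | 2,2'-(tridecane-1,13-diyl)bis(3,4,6-trimethoxy-5-methylphenol) | COc1c(C)c(OC)c(O)c(CCCCCCCCCCCCCc2c(O)c(OC)c(C)c(OC)c2OC)c1OC | intermediate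
11 | 2,2'-(tridecane-1,13-diyl)bis(3,4,6-trimethoxy-5-methylphenyl) diacetate | COc1c(C)c(OC)c(OC(C)=O)c(CCCCCCCCCCCCCc2c(OC(C)=O)c(OC)c(C)c(OC)c2OC)c1OC | intermediate
12 | 3,3'-(tridecane-1,13-diyl)bis(2-acetoxy-5-methoxy-6-methylcyclohexa-2,5-diene-1,4-dione) | COC1=C(C)C(=O)C(OC(C)=O)=C(CCCCCCCCCCCCCC2=C(OC(C)=O)C(=O)C(C)=C(OC)C2=O)C1=O | intermediate
13 | 3,3'-(tridecane-1,13-diyl)bis(2-hydroxy-5-methoxy-6-methylcyclohexa-2,5-diene-1,4-dione) | COC1=C(C)C(=O)C(O)=C(CCCCCCCCCCCCCC2=C(O)C(=O)C(C)=C(OC)C2=O)C1=O | target

## Step count and risk

Total step count: 10. Longest linear sequence: 9 steps (1 to 13 through steps 1–5 and 7–10); step 6 is the one-step side branch.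

**Step 7 (key step).** The most likely failure is self-condensation of the quinone methide competing with carbon–carbon bond formation. This covers dimerisation, oligomerisation and capture by the tert-butoxide released with it. It matters most at the second chain end, where the remaining carbon–magnesium bond is dilute and sits on a magnesium phenoxide aggregate. Protonation of one terminus would stop the reaction at single arylation. The cause is that a bimolecular capture must succeed twice on one chain while the electrophile is kept at low concentration.
The fallback sets out from 4 and 7 and comes back at 10. It forms the same ring–chain junctions by olefination: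
- Benzylation of 4 (benzyl bromide, K2CO3, DMF) gives 2-(benzyloxy)-3,5,6-trimethoxy-4-methylbenzaldehyde F1.
- Heating 7 with triphenylphosphine in MeCN gives undecane-1,11-diylbis(triphenylphosphonium) dibromide F2.
- Double deprotonation of F2 with NaN(SiMe3)2 in THF and two-fold Wittig reaction with F1 gives 1,13-bis[2-(benzyloxy)-3,5,6-trimethoxy-4-methylphenyl]trideca-1,12-diene F3 as an E/Z mixture.
- Hydrogenation over Pd/C saturates both alkenes and removes both benzyl groups, giving 10.

**Step 6.** Wurtz-type coupling and incomplete insertion would give chain-extended and monofunctional organomagnesium species, and a base titre would not reveal them. The cause is that each molecule must undergo two heterogeneous insertions while alkyl bromide is still present. The fallback sets out from 7 and comes back at 8. Halide exchange (NaI, acetone) gives 1,11-diiodoundecane F4. Iodine–lithium exchange with t-BuLi (two equivalents per iodide, Et2O/pentane, −78 °C) gives undecane-1,11-diyldilithium F5. Transmetalation with MgBr2·OEt2 gives 8 without a metal surface.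

**Step 5.** The risk is transfer of the tert-butoxycarbonyl group to the new benzylic oxygen during reduction or work-up, followed by elimination and further hydride delivery (loss of the benzylic hydroxyl), or plain loss of the carbonate. The cause is that any basic oxygen species at the benzylic position starts the cascade meant for step 7. The fallback sets out from 4 and comes back at 6 with the order reversed. NaBH4 in MeOH reduces 4 to 2-(hydroxymethyl)-3,4,6-trimethoxy-5-methylphenol F6. The phenoxide alone is then acylated with Boc2O under phase-transfer conditions (aqueous NaOH, CH2Cl2, Bu4NHSO4, 0 °C), using the acidity difference between phenol and benzylic alcohol.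

**Step 9.** The risk is incomplete or misdirected oxidation. The acetoxy group lowers the electron density of each ring, so harsher treatment may be needed to oxidise both rings. Under such treatment the acetyl group could be lost, and the freed phenol oxygen would then be oxidised together with its para methoxy group, erasing the oxygen differentiation. The fallback sets out from 10 and comes back at 13. It uses the phenol oxygen itself, so the acetate (steps 8 and 10) is bypassed:
- PhI(OAc)2 in MeOH at 0 °C should convert each phenol into its para-quinone monoketal, 2,2'-(tridecane-1,13-diyl)bis(3,4,4,6-tetramethoxy-5-methylcyclohexa-2,5-dien-1-one) F7.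
- In F7 only the methoxy group next to the chain is a vinylogous ester of the single carbonyl. LiOH in aqueous THF should replace it by hydroxide through addition–elimination.
- Dilute HCl then hydrolyses the ketal and gives 13.

This fallback is less precedented in its hydrolysis step than the main route, but it follows a different logic of differentiation.

## Further compounds

F1 | step 7 | 2-(benzyloxy)-3,5,6-trimethoxy-4-methylbenzaldehyde | O=Cc1c(OCc2ccccc2)c(OC)c(C)c(OC)c1OC
F2 | step 7 | undecane-1,11-diylbis(triphenylphosphonium) dibromide | [Br-].[Br-].C(CCCCCCCCCC[P+](c1ccccc1)(c1ccccc1)c1ccccc1)[P+](c1ccccc1)(c1ccccc1)c1ccccc1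
F3 | step 7 | 1,13-bis[2-(benzyloxy)-3,5,6-trimethoxy-4-methylphenyl]trideca-1,12-diene (E/Z mixture) | COc1c(C)c(OC)c(OCc2ccccc2)c(C=CCCCCCCCCCC=Cc2c(OCc3ccccc3)c(OC)c(C)c(OC)c2OC)c1OC
F4 | step 6 | 1,11-diiodoundecane | ICCCCCCCCCCCI
F5 | step 6 | undecane-1,11-diyldilithium | [Li]CCCCCCCCCCC[Li]
F6 | step 5 | 2-(hydroxymethyl)-3,4,6-trimethoxy-5-methylphenol | OCc1c(O)c(OC)c(C)c(OC)c1OC
F7 | step 9 | 2,2'-(tridecane-1,13-diyl)bis(3,4,4,6-tetramethoxy-5-methylcyclohexa-2,5-dien-1-one) | COC1=C(C)C(OC)(OC)C(OC)=C(CCCCCCCCCCCCCC2=C(OC)C(OC)(OC)C(C)=C(OC)C2=O)C1=O
A1 | alternative 1 | (4E,19E)-tricosa-4,19-diene-3,21-dione | CCC(=O)/C=C/CCCCCCCCCCCCC/C=C/C(=O)CC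
A2 | alternative 1 | dimethyl 6,6'-(tridecane-1,13-diyl)bis(3-methyl-2,4-dioxocyclohexane-1-carboxylate) (stereoisomer mixture) | COC(=O)C1C(=O)C(C)C(=O)CC1CCCCCCCCCCCCCC1CC(=O)C(C)C(=O)C1C(=O)OC
A3 | alternative 1 | 5,5'-(tridecane-1,13-diyl)bis(2-methylbenzene-1,3-diol) | Cc1c(O)cc(CCCCCCCCCCCCCc2cc(O)c(C)c(O)c2)cc1O
A4 | alternative 2 | 3-allyl-2-hydroxy-5-methoxy-6-methyl-1,4-benzoquinone | COC1=C(C)C(=O)C(O)=C(CC=C)C1=O
A5 | alternative 2 | undeca-1,10-diene | C=CCCCCCCCC=C
A6 | alternative 2 | (2E,11E)-1,13-bis(2-hydroxy-5-methoxy-6-methyl-1,4-benzoquinon-3-yl)trideca-2,11-diene | COC1=C(C)C(=O)C(O)=C(C/C=C/CCCCCCC/C=C/CC2=C(O)C(=O)C(C)=C(OC)C2=O)C1=O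
A7 | alternative 3 | 2,2'-(tridecane-1,13-diyl)bis[3-tert-butoxy-4-hydroxy-4-(1-methoxyprop-1-en-2-yl)cyclobut-2-en-1-one] (stereoisomer mixture) | O=C1C(CCCCCCCCCCCCCC2=C(OC(C)(C)C)C(O)(C(C)=COC)C2=O)=C(OC(C)(C)C)C1(O)C(C)=COC
A8 | alternative 3 | 3,3'-(tridecane-1,13-diyl)bis(2-tert-butoxy-5-methoxy-6-methylbenzene-1,4-diol) | COc1c(C)c(O)c(OC(C)(C)C)c(CCCCCCCCCCCCCc2c(O)c(OC)c(C)c(O)c2OC(C)(C)C)c1O
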